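**Retrosynthetic overview**

1. The ester C9–O bond is cut first. This gives O‑MOM‑ferulic acid and the C2‑symmetric bis‑MOM diol (the secoisolariciresinol core), whose two hydroxyls are homotopic. The diol comes from a 2,3‑dibenzylsuccinate diester by hydride reduction.
2. Feature used: each of the two identical 4‑hydroxy‑3‑methoxyphenyl (guaiacyl) rings of the core is bound through ring carbon C1 to a benzylic CH2 (C7, C7′). These CH2 groups flank the adjacent stereocentres C8/C8′ (C2/C3 of the butane chain). Both aryl C1–C7 bonds are cut together, giving two CH2CO2H arms activated as N‑acyloxyphthalimides and one arylzinc chloride.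
3. The two CH2CO2H arms are the opened form of a cyclohexene C=C. The end carbons of butadiene become C7/C7′ and the inner carbons leave as CO2. C8/C8′ are the fumarate carbons, set (R,R) by a Diels–Alder reaction on di‑(+)‑menthyl fumarate.
4. The menthyl esters stay in place through the key step, so no ester exchange is needed at epimerisable centres. LiAlH4 finally removes them and returns menthol.
5. Ring order: only one ring is made, the cyclohexene in step 2, and it is opened again in step 3. The three benzene rings are bought and no ring closes later.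

Key step: step 7

Assumption: aluminium‑Lewis‑acid‑promoted additions to (1R,2S,5R)‑menthyl fumarate are taken to give the (1S,2S) cyclohexene, so the (1S,2R,5S) auxiliary is used for the (1R,2R) series; if the sense were opposite, the other menthol enantiomer would be used with no other change.

**Route**

Step 1
Reactants: 1 fumaric acid; 2 (+)-menthol, (1S,2R,5S)-2-isopropyl-5-methylcyclohexan-1-ol
Product: 3 bis[(1S,2R,5S)-menthyl] (E)-but-2-enedioate (di-(+)-menthyl fumarate)
Conditions: 2 (2.1 equiv), p-TsOH·H2O (cat.), toluene, reflux, Dean–Stark trap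
Reagents that add atoms: none
Why: Fischer esterification driven by azeotropic removal of water, which touches neither the E-alkene nor the menthyl stereocentres.

Step 2
Reactants: 3 di-(+)-menthyl fumarate; 4 buta-1,3-diene
Product: 5 bis[(1S,2R,5S)-menthyl] (1R,2R)-cyclohex-4-ene-1,2-dicarboxylate
Conditions: Et2AlCl (2.0 equiv), 4 (excess, condensed in), toluene–hexane, −40 °C; aq. HCl work-up; purify to one diastereomer
Reagents that add atoms: none
Why: Lewis-acid-promoted asymmetric Diels–Alder reaction in which suprafacial addition to the E-alkene fixes the trans relation of C1 and C2, and in which the isopropyl groups of both menthyl esters (aluminium-bound s-trans enoate conformers) cover the same face of the C=C, so that butadiene should add to the open face and give the (1R,2R) adduct.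

Step 3
Reactants: 5 cyclohexene diester
Product: 6 (3R,4R)-3,4-bis{[(1S,2R,5S)-menthyl]oxycarbonyl}hexanedioic acid
Conditions: RuCl3·xH2O (3 mol %), NaIO4 (4.5 equiv), EtOAc–MeCN–H2O, 0 °C to rt
Reagents that add atoms: NaIO4, [Na+].[O-]I(=O)(=O)=O; water, O
Why: catalytic RuO4 oxidative cleavage of a 1,2-disubstituted alkene to two carboxylic acids, which is much faster than attack on saturated menthyl C–H bonds and runs in a non-basic medium where the α-ester stereocentres should not epimerise.

Step 4
Reactants: 6 diacid
Product: 7 bis(1,3-dioxoisoindolin-2-yl) (3R,4R)-3,4-bis{[(1S,2R,5S)-menthyl]oxycarbonyl}hexanedioate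
Conditions: N-hydroxyphthalimide (2.2 equiv), N,N′-diisopropylcarbodiimide (DIC, 2.2 equiv), DMAP (10 mol %), CH2Cl2, rt
Reagents that add atoms: N-hydroxyphthalimide, O=C1c2ccccc2C(=O)N1O
Why: Steglich-type carbodiimide coupling turns both unhindered CH2CO2H groups into redox-active esters, while the menthyl esters are inert and no stereocentre takes part.

Step 5
Reactants: 8 4-bromo-2-methoxyphenol
Product: 9 4-bromo-2-methoxy-1-(methoxymethoxy)benzene
Conditions: NaH (1.2 equiv), MOMCl (1.2 equiv), THF–DMF, 0 °C to rt
Reagents that add atoms: chloromethyl methyl ether, COCCl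
Why: Williamson-type O-alkylation of the sodium phenoxide gives an acetal that should withstand the magnesium, zinc, nickel and hydride reagents used later and that leaves under mild acid.

Step 6
Reactants: 9 aryl bromide
Product: 11 [3-methoxy-4-(methoxymethoxy)phenyl]zinc chloride, via arylmagnesium bromide 10 (not isolated)
Conditions: Mg turnings (1.5 equiv), LiCl (1.25 equiv), iBu2AlH (1 mol %), THF, rt; then ZnCl2 (1.1 equiv, 1.0 M in THF), 0 °C to rt; titrated with I2 and used as the THF solution
Reagents that add atoms: zinc dichloride, Cl[Zn]Cl; magnesium, [Mg] (kept only in intermediate 10)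
Why: LiCl-assisted Grignard formation followed by magnesium-to-zinc transmetalation, to both of which the MOM and methyl ethers are inert, and which leaves no alkyl halide that could compete in step 7.

Step 7
Reactants: 7 bis(N-acyloxyphthalimide) ester; 11 arylzinc chloride
Product: 13 bis[(1S,2R,5S)-menthyl] (2R,3R)-2,3-bis{[3-methoxy-4-(methoxymethoxy)phenyl]methyl}butanedioate, via mono-arylated phthalimide ester 12 (not isolated)
Conditions: NiCl2·glyme (40 mol %), 4,4′-di-tert-butyl-2,2′-bipyridine (80 mol %), 11 (6 equiv), THF–DMF, 25 °C; sat. aq. NH4Cl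
Reagents that add atoms: none
Why: A low-valent aryl–nickel species formed from NiCl2·glyme, the bipyridine and 11 passes one electron to a phthalimide ester of 7, the radical anion breaks at N–O and loses CO2, the primary C7 radical is caught by aryl–nickel, and reductive elimination from the trivalent alkyl(aryl)nickel forms the aryl C1–C7 bond, after which 12 runs through the same cycle at C7′. The closest known reaction type is the nickel-catalysed decarboxylative Negishi-type arylation of primary and secondary alkyl N-acyloxyphthalimides with arylzinc chlorides, used here at two equivalent sites of one molecule. No ring closes and no stereocentre is made. C8 and C8′ sit one carbon away from the radical sites, are never planarised, and see no base strong enough to enolise the esters, so the (R,R) diad of step 2 should pass unchanged, and any leak would show as a diastereomer because the ester groups are chiral. Only chemoselectivity is needed: capture of each radical at nickel has to beat hydrogen abstraction, dimerisation and direct acyl attack by 11, which is helped by three equivalents of 11 and twenty mol % nickel per ester, by the unhindered primary radical, and by the Z-ester geometry that keeps the menthyl C–H bonds out of reach of C7.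

Step 8
Reactants: 13 diaryl diester
Product: 14 (2R,3R)-2,3-bis{[3-methoxy-4-(methoxymethoxy)phenyl]methyl}butane-1,4-diol
Conditions: LiAlH4 (4 equiv), THF, 0 °C to reflux; H2O/aq. NaOH work-up; menthol recovered
Reagents that add atoms: none
Why: LiAlH4 ester reduction proceeds without enolisation, so C8/C8′ should keep the (R,R) configuration, while the MOM acetals and aryl methyl ethers are inert and the auxiliary is released.

Step 9
Reactants: 15 ferulic acid
Product: 17 (E)-3-[3-methoxy-4-(methoxymethoxy)phenyl]prop-2-enoic acid, via methoxymethyl ester 16 (not isolated)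
Conditions: NaH (2.4 equiv), MOMCl (2.4 equiv), DMF, 0 °C to rt; crude 16, LiOH (3 equiv), THF–H2O, rt; 1 M HCl to pH 4, 0 °C
Reagents that add atoms: chloromethyl methyl ether, COCCl; LiOH, [Li+].[OH-] (carboxyl oxygen after acyl–oxygen cleavage)
Why: twofold O-alkylation of phenoxide and carboxylate followed by saponification of the labile methoxymethyl ester, which leaves the base-stable aryl MOM ether and the E-alkene intact.

Step 10
Reactants: 14 diol; 17 O-MOM-ferulic acid
Product: 18 (2R,3R)-4-hydroxy-2,3-bis{[3-methoxy-4-(methoxymethoxy)phenyl]methyl}butyl (E)-3-[3-methoxy-4-(methoxymethoxy)phenyl]prop-2-enoate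
Conditions: 14 (2.0 equiv), 17 (1.0 equiv, slow addition), DIC (1.1 equiv), DMAP (0.2 equiv), CH2Cl2, 0 °C to rt; unreacted 14 recovered
Reagents that add atoms: none
Why: Steglich esterification, which avoids the HCl of an acid chloride preparation that would endanger the MOM ether; because the two hydroxyls of 14 are homotopic, the first acylation gives one compound from either end, and the excess of diol holds back the second acylation.

Step 11
Reactants: 18 tris-MOM monoester
Product: 19 hanultarin, (2R,3R)-4-hydroxy-2,3-bis[(4-hydroxy-3-methoxyphenyl)methyl]butyl (E)-3-(4-hydroxy-3-methoxyphenyl)prop-2-enoate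
Conditions: 2 M aq. HCl–THF (1:4), 40 °C
Reagents that add atoms: none
Why: acid-catalysed acetal hydrolysis of the three aryl MOM ethers, which ionise far more readily than the conjugated ester hydrolyses, while an acyl shift between O9 and O9′ would be degenerate on the C2-symmetric core and no stereocentre is touched.

**Compound list**

1 | fumaric acid | OC(=O)/C=C/C(=O)O | starting material
2 | (+)-menthol, (1S,2R,5S)-2-isopropyl-5-methylcyclohexan-1-ol | O[C@H]1C[C@@H](C)CC[C@@H]1C(C)C | starting material
3 | bis[(1S,2R,5S)-menthyl] (E)-but-2-enedioate | CC(C)[C@H]1CC[C@H](C)C[C@@H]1OC(=O)/C=C/C(=O)O[C@H]1C[C@@H](C)CC[C@@H]1C(C)C | intermediate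
4 | buta-1,3-diene | C=CC=C | starting material
5 | bis[(1S,2R,5S)-menthyl] (1R,2R)-cyclohex-4-ene-1,2-dicarboxylate | CC(C)[C@H]1CC[C@H](C)C[C@@H]1OC(=O)[C@@H]2CC=CC[C@H]2C(=O)O[C@H]3C[C@@H](C)CC[C@@H]3C(C)C | intermediate
6 | (3R,4R)-3,4-bis{[(1S,2R,5S)-menthyl]oxycarbonyl}hexanedioic acid | CC(C)[C@H]1CC[C@H](C)C[C@@H]1OC(=O)[C@H](CC(=O)O)[C@@H](CC(=O)O)C(=O)O[C@H]1C[C@@H](C)CC[C@@H]1C(C)C | intermediate
7 | bis(1,3-dioxoisoindolin-2-yl) (3R,4R)-3,4-bis{[(1S,2R,5S)-menthyl]oxycarbonyl}hexanedioate | CC(C)[C@H]1CC[C@H](C)C[C@@H]1OC(=O)[C@H](CC(=O)ON2C(=O)c3ccccc3C2=O)[C@@H](CC(=O)ON2C(=O)c3ccccc3C2=O)C(=O)O[C@H]1C[C@@H](C)CC[C@@H]1C(C)C | intermediate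
8 | 4-bromo-2-methoxyphenol | COc1cc(Br)ccc1O | starting material
9 | 4-bromo-2-methoxy-1-(methoxymethoxy)benzene | COCOc1ccc(Br)cc1OC | intermediate
10 | [3-methoxy-4-(methoxymethoxy)phenyl]magnesium bromide | COCOc1ccc([Mg]Br)cc1OC | intermediate
11 | [3-methoxy-4-(methoxymethoxy)phenyl]zinc chloride | COCOc1ccc([Zn]Cl)cc1OC | intermediate
12 | bis[(1S,2R,5S)-menthyl] (2R,3R)-2-{[3-methoxy-4-(methoxymethoxy)phenyl]methyl}-3-{2-[(1,3-dioxoisoindolin-2-yl)oxy]-2-oxoethyl}butanedioate | CC(C)[C@H]1CC[C@H](C)C[C@@H]1OC(=O)[C@H](Cc2ccc(OCOC)c(OC)c2)[C@@H](CC(=O)ON2C(=O)c3ccccc3C2=O)C(=O)O[C@H]1C[C@@H](C)CC[C@@H]1C(C)C | intermediate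
13 | bis[(1S,2R,5S)-menthyl] (2R,3R)-2,3-bis{[3-methoxy-4-(methoxymethoxy)phenyl]methyl}butanedioate | CC(C)[C@H]1CC[C@H](C)C[C@@H]1OC(=O)[C@H](Cc2ccc(OCOC)c(OC)c2)[C@@H](Cc2ccc(OCOC)c(OC)c2)C(=O)O[C@H]1C[C@@H](C)CC[C@@H]1C(C)C | intermediate
14 | (2R,3R)-2,3-bis{[3-methoxy-4-(methoxymethoxy)phenyl]methyl}butane-1,4-diol | OC[C@H](Cc1ccc(OCOC)c(OC)c1)[C@H](CO)Cc1ccc(OCOC)c(OC)c1 | intermediate
15 | ferulic acid | COc1cc(/C=C/C(=O)O)ccc1O | starting material
16 | methoxymethyl (E)-3-[3-methoxy-4-(methoxymethoxy)phenyl]prop-2-enoate | COCOC(=O)/C=C/c1ccc(OCOC)c(OC)c1 | intermediate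
17 | (E)-3-[3-methoxy-4-(methoxymethoxy)phenyl]prop-2-enoic acid | COCOc1ccc(/C=C/C(=O)O)cc1OC | intermediate
18 | (2R,3R)-4-hydroxy-2,3-bis{[3-methoxy-4-(methoxymethoxy)phenyl]methyl}butyl (E)-3-[3-methoxy-4-(methoxymethoxy)phenyl]prop-2-enoate | COCOc1ccc(/C=C/C(=O)OC[C@H](Cc2ccc(OCOC)c(OC)c2)[C@H](CO)Cc2ccc(OCOC)c(OC)c2)cc1OC | intermediate
19 | hanultarin | COc1cc(/C=C/C(=O)OC[C@H](Cc2ccc(O)c(OC)c2)[C@H](CO)Cc2ccc(O)c(OC)c2)ccc1O | target

**Step count**

Total steps: 11. Longest linear sequence: 8 (steps 1, 2, 3, 4, 7, 8, 10, 11).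

**Steps most likely to fail**

Step 7.
- Risk: each primary radical may be quenched by hydrogen abstraction before a catalytic aryl–nickel species captures it. The reaction may stall after the first arylation. The arylzinc may also attack the activated acyl groups directly.
- Fallback: radical generation and aryl transfer are separated.
  - It sets out from 7. Light-driven decarboxylative borylation (bis(catecholato)diboron, DMAc, blue LED, rt) offers the radical a trap at stoichiometric concentration and should give the bis(catechol boronate) F1.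
  - F1 is exchanged in the same flask with pinacol/Et3N to the bis(pinacol boronate) F2.
  - A twofold Suzuki–Miyaura coupling of F2 with aryl bromide 9 (Pd(OAc)2, RuPhos, K3PO4, toluene–H2O, 80 °C) forms the same two aryl–C7 bonds by a two-electron path. It comes back to the route at 13.

Step 10.
- Risk: the two hydroxyls react independently, so over-acylation and low conversion to the monoester limit the step.
- Fallback: the two ends are differentiated before the ester is made.
  - It sets out from 14. NaH (1.0 equiv) in THF followed by TBSCl (1.0 equiv) silylates the poorly soluble monosodium alkoxide and should give the mono-TBS ether F3.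
  - Steglich esterification of F3, now run with an excess of 17, gives the silylated ferulate F4.
  - The aqueous HCl–THF conditions of step 11 remove the primary silyl ether together with the three MOM groups. The fallback comes back at 19.

Step 11.
- Risk: the acid may cleave the feruloyl ester. The electron-rich rings or the free alcohol may capture the released formaldehyde. Acetal cleavage may also stop short of completion.
- Fallback: the acid step is moved to a stage without an ester, and the last bond is made without protecting groups.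
  - It sets out from 14. HCl in MeOH at 40 °C gives (−)-secoisolariciresinol F5.
  - Ferulic acid 15 is converted with vinyl acetate (Hg(OAc)2 cat., H2SO4 cat., THF) to vinyl ferulate F6.
  - Transesterification of F5 with F6 is catalysed by an immobilised lipase (Thermomyces lanuginosus or Candida antarctica B) in 2-methylbutan-2-ol at 45 °C and is stopped at partial conversion. It acylates only a primary aliphatic hydroxyl and leaves all phenols free. The fallback comes back at 19.

**Further compounds**

F1 | step 7 | bis[(1S,2R,5S)-menthyl] (2R,3R)-2,3-bis[(1,3,2-benzodioxaborol-2-yl)methyl]butanedioate | CC(C)[C@H]1CC[C@H](C)C[C@@H]1OC(=O)[C@H](CB2Oc3ccccc3O2)[C@@H](CB2Oc3ccccc3O2)C(=O)O[C@H]1C[C@@H](C)CC[C@@H]1C(C)C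
F2 | step 7 | bis[(1S,2R,5S)-menthyl] (2R,3R)-2,3-bis[(4,4,5,5-tetramethyl-1,3,2-dioxaborolan-2-yl)methyl]butanedioate | CC(C)[C@H]1CC[C@H](C)C[C@@H]1OC(=O)[C@H](CB2OC(C)(C)C(C)(C)O2)[C@@H](CB2OC(C)(C)C(C)(C)O2)C(=O)O[C@H]1C[C@@H](C)CC[C@@H]1C(C)C
F3 | step 10 | (2R,3R)-4-[(tert-butyldimethylsilyl)oxy]-2,3-bis{[3-methoxy-4-(methoxymethoxy)phenyl]methyl}butan-1-ol | CC(C)(C)[Si](C)(C)OC[C@H](Cc1ccc(OCOC)c(OC)c1)[C@H](CO)Cc1ccc(OCOC)c(OC)c1
F4 | step 10 | (2R,3R)-4-[(tert-butyldimethylsilyl)oxy]-2,3-bis{[3-methoxy-4-(methoxymethoxy)phenyl]methyl}butyl (E)-3-[3-methoxy-4-(methoxymethoxy)phenyl]prop-2-enoate | COCOc1ccc(/C=C/C(=O)OC[C@H](Cc2ccc(OCOC)c(OC)c2)[C@H](CO[Si](C)(C)C(C)(C)C)Cc2ccc(OCOC)c(OC)c2)cc1OC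
F5 | step 11 | (−)-secoisolariciresinol, (2R,3R)-2,3-bis[(4-hydroxy-3-methoxyphenyl)methyl]butane-1,4-diol | OC[C@H](Cc1ccc(O)c(OC)c1)[C@H](CO)Cc1ccc(O)c(OC)c1
F6 | step 11 | ethenyl (E)-3-(4-hydroxy-3-methoxyphenyl)prop-2-enoate (vinyl ferulate) | COc1cc(/C=C/C(=O)OC=C)ccc1O
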